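**Retrosynthetic overview** (butane locants: C1 carries the guaiacyl ring, C4 the syringyl ring)
- The target comes from exhaustive reduction of an erythro 2,3-dimethyl-1,4-diaryl-butane-1,4-dione: both C=O become CH2 and both O-benzyl groups become OH.
- The diketone comes from a guaiacyl aryllithium adding to a Weinreb amide, plus hydrolysis of a SAMP hydrazone that masks the syringyl ketone.
- Key C2–C3 bond: the SAMP-hydrazone azaenolate of the syringyl ethyl ketone (α-carbon as nucleophile) displaces the triflate of an (R)-lactate-derived α-triflyloxy Weinreb amide (α-carbon as electrophile, an enolonium equivalent). Two carbonyl α-carbons are joined; C3 is set by the auxiliary and C2 by the chiral pool with SN2 inversion.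
- No ring is formed; both benzene rings are bought.

Assumption: all numbered starting materials and the auxiliary are catalogue items; hydrazone C=N geometry is drawn E where given and does not matter for the route.

Note on descriptors: the carbonyl-stage intermediates are 2R,3S and the target is 2S,3R on the same locants. Only the CIP priorities change; no centre is inverted after step 5.

**Step 1**
Reactants: 1 methyl (R)-lactate
Product: 2 (R)-2-hydroxy-N-methoxy-N-methylpropanamide
Conditions: MeNH(OMe)·HCl, iPrMgCl (3.2 equiv), THF, −20 → 0 °C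
Reagents that add atoms: N,O-dimethylhydroxylamine hydrochloride, Cl.CNOC
Why: Weinreb aminolysis of the ester by the chloromagnesium amide formed in the flask; the lactate centre is untouched because the hydroxyl is held as its magnesium alkoxide, which blocks enolisation.

**Step 2**
Reactants: 2 (R)-2-hydroxy-N-methoxy-N-methylpropanamide
Product: 3 (R)-1-(methoxy(methyl)amino)-1-oxopropan-2-yl trifluoromethanesulfonate
Conditions: Tf2O, 2,6-lutidine, CH2Cl2, −78 °C; cold silica plug, used at once
Reagents that add atoms: trifluoromethanesulfonic anhydride, O=S(=O)(OS(=O)(=O)C(F)(F)F)C(F)(F)F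
Why: O-sulfonylation of a secondary alcohol, with retention because only the O–H bond reacts; it turns the lactate α-carbon into the electrophilic α-acyl cation (enolonium) equivalent.

**Step 3**
Reactants: 4 1-(4-hydroxy-3,5-dimethoxyphenyl)propan-1-one
Product: 5 1-(4-(benzyloxy)-3,5-dimethoxyphenyl)propan-1-one
Conditions: BnBr, K2CO3, DMF, 60 °C
Reagents that add atoms: benzyl bromide, BrCc1ccccc1
Why: Williamson ether synthesis on the phenoxide; the benzyl ether survives the later strong bases and is removed in the final hydrogenation.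

**Step 4**
Reactants: 5 1-(4-(benzyloxy)-3,5-dimethoxyphenyl)propan-1-one; 6 (S)-1-amino-2-(methoxymethyl)pyrrolidine (SAMP)
Product: 7 (S,E)-N-(1-(4-(benzyloxy)-3,5-dimethoxyphenyl)propylidene)-2-(methoxymethyl)pyrrolidin-1-amine
Conditions: TsOH·H2O (cat.), toluene, reflux, Dean–Stark
Reagents that add atoms: none
Why: Acid-catalysed hydrazone condensation with azeotropic water removal; it installs the Enders auxiliary and creates no new stereocentre.

**Step 5 (key step)**
Reactants: 7 (S,E)-N-(1-(4-(benzyloxy)-3,5-dimethoxyphenyl)propylidene)-2-(methoxymethyl)pyrrolidin-1-amine; 3 (R)-1-(methoxy(methyl)amino)-1-oxopropan-2-yl trifluoromethanesulfonate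
Product: 9 (2R,3S)-4-(4-(benzyloxy)-3,5-dimethoxyphenyl)-N-methoxy-N,2,3-trimethyl-4-(((S)-2-(methoxymethyl)pyrrolidin-1-yl)imino)butanamide, via lithium azaenolate 8 (not isolated)
Conditions: LiN(iPr)2, THF, 0 °C, 4 h; then 3 in THF, −100 → −78 °C; pH 7 buffer
Reagents that add atoms: none
Why: Proposed new method: an Enders SAMP-hydrazone α-alkylation run with a secondary α-triflyloxy amide instead of a primary halide; azaenolate 8 (E C=C, lithium chelated by the methoxymethyl arm) reacts on its open face and sets C3 as S in the usual SAMP sense, while the triflate carbon of 3 is displaced by SN2 with inversion to give 2R, the amide carbonyl activating substitution and its low α-acidity at −100 °C holding back elimination and acyl attack; the closest known reaction types are displacement of α-triflyloxy esters by imide and ester enolates with inversion, and SAMP/RAMP alkylation of ketones.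

**Step 6**
Reactants: 9 (2R,3S)-4-(4-(benzyloxy)-3,5-dimethoxyphenyl)-N-methoxy-N,2,3-trimethyl-4-(((S)-2-(methoxymethyl)pyrrolidin-1-yl)imino)butanamide; 10 1-(benzyloxy)-4-bromo-2-methoxybenzene
Product: 13 (2R,3S)-1-(4-(benzyloxy)-3-methoxyphenyl)-4-(4-(benzyloxy)-3,5-dimethoxyphenyl)-2,3-dimethylbutane-1,4-dione, via aryllithium 11 (not isolated), via keto hydrazone 12 (not isolated)
Conditions: 10, n-BuLi, THF, −78 °C; then 9, −78 → −40 °C; then sat. aq. oxalic acid, Et2O, rt
Reagents that add atoms: water, O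
Why: Bromine–lithium exchange, Weinreb ketone synthesis and Enders two-phase oxalic acid hydrazone hydrolysis; no stereocentre is made, and C2 and C3 are preserved because the chelated tetrahedral adduct and the mild hydrolysis, which keeps the freed hydrazine protonated in the water layer, do not enolise the ketones.

**Step 7**
Reactants: 13 (2R,3S)-1-(4-(benzyloxy)-3-methoxyphenyl)-4-(4-(benzyloxy)-3,5-dimethoxyphenyl)-2,3-dimethylbutane-1,4-dione
Product: 15 4-((2R,3S)-4-(4-hydroxy-3-methoxyphenyl)-2,3-dimethylbutyl)-2,6-dimethoxyphenol, via diol 14 (not isolated)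
Conditions: NaBH4, THF–MeOH, 0 °C → rt; then AcOH, Pd(OH)2 on carbon, H2 (4 bar), MeOH–AcOH, 40 °C
Reagents that add atoms: none
Why: Hydride reduction followed by catalytic hydrogenolysis of the two p-oxygenated benzylic C–O bonds and both benzyl ethers; reducing first removes the 1,4-diketone before any acid is present, so a Paal–Knorr furan cannot erase C2 and C3, and the carbinol centres made by NaBH4 are themselves removed.

**Compound list**
1 | methyl (R)-lactate | C[C@@H](O)C(=O)OC | starting material
2 | (R)-2-hydroxy-N-methoxy-N-methylpropanamide | C[C@@H](O)C(=O)N(C)OC | intermediate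
3 | (R)-1-(methoxy(methyl)amino)-1-oxopropan-2-yl trifluoromethanesulfonate | C[C@@H](OS(=O)(=O)C(F)(F)F)C(=O)N(C)OC | intermediate
4 | 1-(4-hydroxy-3,5-dimethoxyphenyl)propan-1-one (propiosyringone) | CCC(=O)c1cc(OC)c(O)c(OC)c1 | starting material
5 | 1-(4-(benzyloxy)-3,5-dimethoxyphenyl)propan-1-one | CCC(=O)c1cc(OC)c(OCc2ccccc2)c(OC)c1 | intermediate
6 | (S)-1-amino-2-(methoxymethyl)pyrrolidine (SAMP, recoverable auxiliary) | COC[C@@H]1CCCN1N | starting material
7 | (S,E)-N-(1-(4-(benzyloxy)-3,5-dimethoxyphenyl)propylidene)-2-(methoxymethyl)pyrrolidin-1-amine | CC/C(c1cc(OC)c(OCc2ccccc2)c(OC)c1)=N\N1CCC[C@H]1COC | intermediate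
8 | lithium azaenolate of 7, E C=C (not isolated) | C/C=C(\c1cc(OC)c(OCc2ccccc2)c(OC)c1)N([Li])N1CCC[C@H]1COC | intermediate
9 | (2R,3S)-4-(4-(benzyloxy)-3,5-dimethoxyphenyl)-N-methoxy-N,2,3-trimethyl-4-(((S)-2-(methoxymethyl)pyrrolidin-1-yl)imino)butanamide (C=N geometry not controlled) | COC[C@@H]1CCCN1N=C(c1cc(OC)c(OCc2ccccc2)c(OC)c1)[C@@H](C)[C@@H](C)C(=O)N(C)OC | intermediate
10 | 1-(benzyloxy)-4-bromo-2-methoxybenzene | COc1cc(Br)ccc1OCc1ccccc1 | starting material
11 | (4-(benzyloxy)-3-methoxyphenyl)lithium (not isolated) | COc1cc([Li])ccc1OCc1ccccc1 | intermediate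
12 | (2R,3S)-1-(4-(benzyloxy)-3-methoxyphenyl)-4-(4-(benzyloxy)-3,5-dimethoxyphenyl)-4-(((S)-2-(methoxymethyl)pyrrolidin-1-yl)imino)-2,3-dimethylbutan-1-one (not isolated) | COC[C@@H]1CCCN1N=C(c1cc(OC)c(OCc2ccccc2)c(OC)c1)[C@@H](C)[C@@H](C)C(=O)c1ccc(OCc2ccccc2)c(OC)c1 | intermediate
13 | (2R,3S)-1-(4-(benzyloxy)-3-methoxyphenyl)-4-(4-(benzyloxy)-3,5-dimethoxyphenyl)-2,3-dimethylbutane-1,4-dione | O=C(c1cc(OC)c(OCc2ccccc2)c(OC)c1)[C@@H](C)[C@@H](C)C(=O)c1ccc(OCc2ccccc2)c(OC)c1 | intermediate
14 | (2R,3S)-1-(4-(benzyloxy)-3-methoxyphenyl)-4-(4-(benzyloxy)-3,5-dimethoxyphenyl)-2,3-dimethylbutane-1,4-diol, C1 and C4 carbinol epimers (not isolated) | OC(c1cc(OC)c(OCc2ccccc2)c(OC)c1)[C@@H](C)[C@@H](C)C(O)c1ccc(OCc2ccccc2)c(OC)c1 | intermediate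
15 | 4-((2R,3S)-4-(4-hydroxy-3-methoxyphenyl)-2,3-dimethylbutyl)-2,6-dimethoxyphenol | COc1cc(C[C@H](C)[C@H](C)Cc2cc(OC)c(O)c(OC)c2)ccc1O | target

**Totals**
Total step count: 7. Longest linear sequence: 5 (steps 3, 4, 5, 6, 7; the lactate arm through steps 1, 2, 5, 6, 7 is equally long).

**Three steps most likely to fail**

Step 5. A strongly basic azaenolate may eliminate the secondary triflate to the acrylamide or attack the amide carbonyl. The azaenolate geometry of an aryl ketone hydrazone, and so the sense at C3, is also less certain than for dialkyl ketones. The fallback replaces the SN2 displacement by an oxidative enolate heterocoupling and sets out from 7. Commercial 1-(4-hydroxy-3-methoxyphenyl)propan-1-one F1 is benzylated (BnBr, K2CO3, DMF) to 1-(4-(benzyloxy)-3-methoxyphenyl)propan-1-one F2. Its lithium (Z)-enolate F3 (LiN(iPr)2, THF, −78 °C) is mixed with azaenolate 8 made from 7, and the mixture is oxidised with CuCl2 in DMF–THF at −78 °C. C3 is still set by the auxiliary, but C2 is no longer controlled. The cross-coupled product is separated from homodimers and from its C2 epimer by chromatography, and the route is rejoined at 12, which is hydrolysed as in step 6.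

Step 6. Freeing the hydrazone next to a second ketone is delicate: liberated SAMP can condense with the 1,4-diketone to an N-aminopyrrole, acid can close a furan, and either would erase both stereocentres. The fallback never forms a 1,4-diketone and sets out from 12, isolated after a neutral NH4Cl quench. NaBH4 (THF–MeOH, 0 °C) reduces the free ketone to (2R,3S)-1-(4-(benzyloxy)-3-methoxyphenyl)-4-(4-(benzyloxy)-3,5-dimethoxyphenyl)-4-(((S)-2-(methoxymethyl)pyrrolidin-1-yl)imino)-2,3-dimethylbutan-1-ol F4. Ozonolysis of the hydrazone (O3, CH2Cl2, −78 °C) gives (2S,3R)-4-(4-(benzyloxy)-3-methoxyphenyl)-1-(4-(benzyloxy)-3,5-dimethoxyphenyl)-4-hydroxy-2,3-dimethylbutan-1-one F5, in equilibrium with its lactol. A second NaBH4 reduction gives the diol, so the route is rejoined at 14 and finished by the hydrogenolysis half of step 7.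

Step 7. Hydrogenolysis may stall at a 2,5-diaryl-3,4-dimethyltetrahydrofuran or a mono-alcohol, and borate salts from the telescoped reduction may slow the catalyst. The fallback replaces catalytic C–O hydrogenolysis by ionic deoxygenation and sets out from 14, isolated after aqueous work-up. Et3SiH with BF3·OEt2 (CH2Cl2, −78 → 0 °C) reduces both benzylic alcohols through p-alkoxybenzyl cations, and also opens any tetrahydrofuran, to give 1-(benzyloxy)-4-((2S,3R)-4-(4-(benzyloxy)-3,5-dimethoxyphenyl)-2,3-dimethylbutyl)-2-methoxybenzene F6. Neutral debenzylation (H2, Pd on carbon, EtOAc–EtOH, rt) then rejoins the route at 15.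

**Further compounds**
F1 | step 5 | 1-(4-hydroxy-3-methoxyphenyl)propan-1-one | CCC(=O)c1ccc(O)c(OC)c1
F2 | step 5 | 1-(4-(benzyloxy)-3-methoxyphenyl)propan-1-one | CCC(=O)c1ccc(OCc2ccccc2)c(OC)c1
F3 | step 5 | lithium (Z)-1-(4-(benzyloxy)-3-methoxyphenyl)prop-1-en-1-olate | C/C=C(\O[Li])c1ccc(OCc2ccccc2)c(OC)c1
F4 | step 6 | (2R,3S)-1-(4-(benzyloxy)-3-methoxyphenyl)-4-(4-(benzyloxy)-3,5-dimethoxyphenyl)-4-(((S)-2-(methoxymethyl)pyrrolidin-1-yl)imino)-2,3-dimethylbutan-1-ol | COC[C@@H]1CCCN1N=C(c1cc(OC)c(OCc2ccccc2)c(OC)c1)[C@@H](C)[C@@H](C)C(O)c1ccc(OCc2ccccc2)c(OC)c1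
F5 | step 6 | (2S,3R)-4-(4-(benzyloxy)-3-methoxyphenyl)-1-(4-(benzyloxy)-3,5-dimethoxyphenyl)-4-hydroxy-2,3-dimethylbutan-1-one | O=C(c1cc(OC)c(OCc2ccccc2)c(OC)c1)[C@@H](C)[C@@H](C)C(O)c1ccc(OCc2ccccc2)c(OC)c1
F6 | step 7 | 1-(benzyloxy)-4-((2S,3R)-4-(4-(benzyloxy)-3,5-dimethoxyphenyl)-2,3-dimethylbutyl)-2-methoxybenzene | COc1cc(C[C@H](C)[C@H](C)Cc2cc(OC)c(OCc3ccccc3)c(OC)c2)ccc1OCc1ccccc1
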